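**Plan**

- Retrosynthesis: the last cut removes only acid-labile masks (two tert-butyl esters, three catechol isopropylidene ketals). The strategic cut breaks the three aryl–Cβ bonds of the caffeoyl esters at once, giving a quinate 1,3,5-triacrylate and an iodobenzodioxole. The three acrylate C(=O)–O bonds and the succinyl C(=O)–O4 bond are then cut back to (−)-quinic acid.
- Enabling feature: on the cyclohexane ring (quaternary C1 carrying the carboxyl carbon and O1, succinate on O4), the esters on O1, O3 and O5 are all prop-2-enoates whose β-carbon is bonded to a benzene ring oxygenated at its 3- and 4-positions. Each is therefore the arylation product of a plain acrylate.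
- Forward order: no ring is made (the cyclohexane comes from quinic acid, the benzene rings from a benzodioxole). The chain is joined as C1 tert-butyl ester, O3/O5 silyl ethers, O4 succinate, desilylation, three acrylates on O1/O3/O5, three aryl groups, then one acidolysis.
- Stereochemistry: the four ring stereocentres are those of (−)-quinic acid, and only their O–H bonds are ever changed. The three E alkenes are set by syn insertion and syn β-hydride elimination in the arylation.

Key step: step 7

Remark: quinic acid numbering is used throughout (C1 bears the carboxyl group; O3 is cis and O5 trans to O4). The target SMILES has O1, O3 and O4 on one ring face and O5 and the carboxyl carbon on the other, which is the arrangement of natural (−)-quinic acid ((1S,3R,4S,5R) in the parent acid), and every quinate below keeps it.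

**Route**

Step 1
Reactants: 1 (−)-quinic acid; 2 O-tert-butyl-N,N'-diisopropylisourea
Product: 3 tert-butyl (−)-quinate
Conditions: 2 (3 equiv), DMF, rt → 40 °C
Reagents that add atoms: O-tert-butyl-N,N'-diisopropylisourea 2, CC(C)NC(=NC(C)C)OC(C)(C)C
Why: In this O-alkylisourea esterification the carboxylic acid protonates the reagent and the carboxylate then takes up the tert-butyl group, whereas the four hydroxyls are not acidic enough to activate the isourea and should stay free; no stereocentre is involved.

Step 2
Reactants: 3 tert-butyl (−)-quinate; 4 tert-butyldimethylsilyl chloride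
Product: 5 tert-butyl 3,5-bis-O-(tert-butyldimethylsilyl)quinate
Conditions: TBSCl (2.3 equiv), imidazole (5 equiv), DMF, 0 °C → rt
Reagents that add atoms: tert-butyldimethylsilyl chloride 4, CC(C)(C)[Si](C)(C)Cl
Why: Silyl ether formation on quinate esters is known to take the two outer secondary hydroxyls O3 and O5 and to leave the flanked O4–H and the tertiary O1–H free, and the bulky tert-butyl ester should not lactonise onto O5.

Step 3
Reactants: 5 tert-butyl 3,5-bis-O-(tert-butyldimethylsilyl)quinate; 6 4-tert-butoxy-4-oxobutanoic acid (mono-tert-butyl succinate)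
Product: 7 tert-butyl 4-O-(4-tert-butoxy-4-oxobutanoyl)-3,5-bis-O-(tert-butyldimethylsilyl)quinate
Conditions: 6 (2 equiv), DCC (2 equiv), DMAP (0.5 equiv), CH2Cl2, 0 °C → rt
Reagents that add atoms: 4-tert-butoxy-4-oxobutanoic acid 6, CC(C)(C)OC(=O)CCC(=O)O
Why: In this Steglich esterification the acylpyridinium ion formed from the half ester should acylate the only free secondary hydroxyl (O4), the tertiary O1–H being far less reactive.

Step 4
Reactants: 7 tert-butyl 4-O-(4-tert-butoxy-4-oxobutanoyl)-3,5-bis-O-(tert-butyldimethylsilyl)quinate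
Product: 8 tert-butyl 4-O-(4-tert-butoxy-4-oxobutanoyl)quinate (free O1–H, O3–H and O5–H)
Conditions: HF·pyridine, pyridine, THF, 0 °C → rt (polypropylene vessel)
Reagents that add atoms: none
Why: Fluoride-driven Si–O cleavage in a weakly acidic medium should remove both silyl ethers while sparing the tert-butyl esters, and since no alkoxide is formed the O4 succinate is not expected to migrate to O3 or O5.

Step 5
Reactants: 8 tert-butyl 4-O-(4-tert-butoxy-4-oxobutanoyl)quinate; 9 acryloyl chloride
Product: 10 tert-butyl 1,3,5-tri-O-acryloyl-4-O-(4-tert-butoxy-4-oxobutanoyl)quinate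
Conditions: acryloyl chloride (6 equiv), Et3N (8 equiv), DMAP (0.5 equiv), BHT (cat), CH2Cl2, −20 °C → rt
Reagents that add atoms: acryloyl chloride 9, C=CC(=O)Cl
Why: DMAP-catalysed acylation with this small, very reactive acid chloride should esterify the two secondary hydroxyls quickly (which ends any chance of succinyl migration) and then, with excess reagent and time, the tertiary O1–H, while BHT holds back radical polymerisation.

Step 6
Reactants: 11 2,2-dimethyl-1,3-benzodioxole; 12 N-iodosuccinimide
Product: 13 5-iodo-2,2-dimethyl-1,3-benzodioxole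
Conditions: NIS (1.05 equiv), TFA (0.1 equiv), MeCN, rt, dark
Reagents that add atoms: N-iodosuccinimide 12, O=C1CCC(=O)N1I
Why: Electrophilic aromatic iodination by acid-activated NIS should occur para to a ring oxygen at C5, the only unhindered activated position of the symmetric arene, and catalytic anhydrous acid should not open the ketal.

Step 7
Reactants: 10 tert-butyl 1,3,5-tri-O-acryloyl-4-O-(4-tert-butoxy-4-oxobutanoyl)quinate; 13 5-iodo-2,2-dimethyl-1,3-benzodioxole
Product: 14 tert-butyl 4-O-(4-tert-butoxy-4-oxobutanoyl)-1,3,5-tris-O-[(E)-3-(2,2-dimethyl-1,3-benzodioxol-5-yl)prop-2-enoyl]quinate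
Conditions: 13 (3.6 equiv), Pd(OAc)2 (10 mol %), Bu4NCl (3 equiv), NaHCO3 (8 equiv), DMF, 65 °C, argon
Reagents that add atoms: 5-iodo-2,2-dimethyl-1,3-benzodioxole 13, CC1(C)Oc2ccc(I)cc2O1
Why: Pd(OAc)2 is reduced in the flask to zerovalent palladium, which inserts into the C–I bond of 13; the arylpalladium iodide adds syn across each acrylate with the aryl group going to the unsubstituted CH2 terminus, syn β-hydride elimination from the rotamer with aryl and ester anti releases the (E)-cinnamate, and bicarbonate takes up HI to return zerovalent palladium. The closest known reaction type is the ligand-free, phase-transfer Mizoroki–Heck arylation of acrylate esters by electron-rich aryl iodides. No ring is closed and no stereocentre is created, so the four ring stereocentres, none of which carries an acidic hydrogen, pass through unchanged. The step needs β-regioselectivity and E geometry, both secured by the polarised, terminally unsubstituted acrylate, and it needs all three acrylates to react, which their separation across the ring and an excess of 13 should allow. Chemoselectivity rests on the mild solid base and moderate temperature, which should leave the six ester groups and the benzodioxole ketals alone, and on a second arylation of the product cinnamates being much slower than the first.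

Step 8
Reactants: 14 tert-butyl 4-O-(4-tert-butoxy-4-oxobutanoyl)-1,3,5-tris-O-[(E)-3-(2,2-dimethyl-1,3-benzodioxol-5-yl)prop-2-enoyl]quinate
Product: 15 1,3,5-tri-O-[(E)-caffeoyl]-4-O-succinyl-(−)-quinic acid (target)
Conditions: TFA/H2O (9:1), 0 °C → rt, argon, dark; evaporation, reverse-phase chromatography
Reagents that add atoms: none
Why: In this acidolysis TFA should cleave both tert-butyl esters by alkyl–oxygen fission and, with water, hydrolyse the three catechol isopropylidene ketals, while the carboxylic esters and E alkenes are stable to acid and, with every ring oxygen acylated and no base present, neither acyl migration nor ester hydrolysis is expected.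

**Compound list**

1 | (−)-quinic acid, (1S,3R,4S,5R)-1,3,4,5-tetrahydroxycyclohexane-1-carboxylic acid | O[C@H]1[C@H](O)C[C@](O)(C(=O)O)C[C@H]1O | starting material
2 | O-tert-butyl-N,N'-diisopropylisourea | CC(C)NC(=NC(C)C)OC(C)(C)C | starting material
3 | tert-butyl (−)-quinate | O[C@H]1[C@H](O)C[C@](O)(C(=O)OC(C)(C)C)C[C@H]1O | intermediate
4 | tert-butyldimethylsilyl chloride | CC(C)(C)[Si](C)(C)Cl | starting material
5 | tert-butyl 3,5-bis-O-(tert-butyldimethylsilyl)quinate | O[C@H]1[C@H](O[Si](C)(C)C(C)(C)C)C[C@](O)(C(=O)OC(C)(C)C)C[C@H]1O[Si](C)(C)C(C)(C)C | intermediate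
6 | 4-tert-butoxy-4-oxobutanoic acid (mono-tert-butyl succinate) | CC(C)(C)OC(=O)CCC(=O)O | starting material
7 | tert-butyl 4-O-(4-tert-butoxy-4-oxobutanoyl)-3,5-bis-O-(tert-butyldimethylsilyl)quinate | CC(C)(C)OC(=O)CCC(=O)O[C@H]1[C@H](O[Si](C)(C)C(C)(C)C)C[C@](O)(C(=O)OC(C)(C)C)C[C@H]1O[Si](C)(C)C(C)(C)C | intermediate
8 | tert-butyl 4-O-(4-tert-butoxy-4-oxobutanoyl)quinate | CC(C)(C)OC(=O)CCC(=O)O[C@H]1[C@H](O)C[C@](O)(C(=O)OC(C)(C)C)C[C@H]1O | intermediate
9 | acryloyl chloride | C=CC(=O)Cl | starting material
10 | tert-butyl 1,3,5-tri-O-acryloyl-4-O-(4-tert-butoxy-4-oxobutanoyl)quinate | CC(C)(C)OC(=O)CCC(=O)O[C@H]1[C@H](OC(=O)C=C)C[C@](OC(=O)C=C)(C(=O)OC(C)(C)C)C[C@H]1OC(=O)C=C | intermediate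
11 | 2,2-dimethyl-1,3-benzodioxole | CC1(C)Oc2ccccc2O1 | starting material
12 | N-iodosuccinimide | O=C1CCC(=O)N1I | starting material
13 | 5-iodo-2,2-dimethyl-1,3-benzodioxole | CC1(C)Oc2ccc(I)cc2O1 | intermediate
14 | tert-butyl 4-O-(4-tert-butoxy-4-oxobutanoyl)-1,3,5-tris-O-[(E)-3-(2,2-dimethyl-1,3-benzodioxol-5-yl)prop-2-enoyl]quinate | CC(C)(C)OC(=O)CCC(=O)O[C@H]1[C@H](OC(=O)/C=C/c2ccc3OC(C)(C)Oc3c2)C[C@](OC(=O)/C=C/c2ccc3OC(C)(C)Oc3c2)(C(=O)OC(C)(C)C)C[C@H]1OC(=O)/C=C/c1ccc2OC(C)(C)Oc2c1 | intermediate
15 | 1,3,5-tri-O-[(E)-caffeoyl]-4-O-succinyl-(−)-quinic acid | O=C(O)CCC(=O)O[C@H]1[C@H](OC(=O)/C=C/c2ccc(O)c(O)c2)C[C@](OC(=O)/C=C/c2ccc(O)c(O)c2)(C(=O)O)C[C@H]1OC(=O)/C=C/c1ccc(O)c(O)c1 | target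

**Count and risks**

Total step count: 8. Longest linear sequence: 7 (steps 1 to 5, 7 and 8 from quinic acid); step 6 is a one-step side branch.

Steps most likely to fail:

Step 5. The acylation may stall at the 3,5-diacrylate because the tertiary, axial O1 hydroxyl reacts slowly. The long exposure to base and excess acid chloride needed to force it may let the acrylates already present oligomerise. The fallback separates the hard acylation from the easy ones and sets out from 7, whose only free hydroxyl is O1. Acryloylation there under forcing conditions (9 in large excess, Et3N, DMAP 1 equiv, BHT, 1,2-dichloroethane, 50 °C) should give tert-butyl 1-O-acryloyl-4-O-(4-tert-butoxy-4-oxobutanoyl)-3,5-bis-O-(tert-butyldimethylsilyl)quinate F1. HF·pyridine in THF should then free O3 and O5 to give tert-butyl 1-O-acryloyl-4-O-(4-tert-butoxy-4-oxobutanoyl)quinate F2. A short, cold acryloylation of the two secondary hydroxyls (9, Et3N, catalytic DMAP, CH2Cl2, −20 °C) comes back to the route at 10.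

Step 7. The catalyst may aggregate to palladium black before all three acrylates are arylated, leaving partly arylated esters, and longer heating with base may start ester cleavage. The fallback is an oxidative boron Heck reaction, which forms the same three aryl–Cβ bonds from the same 10 but begins by transmetalation to divalent palladium and runs near room temperature. Setting out from 13, Miyaura borylation (bis(pinacolato)diboron, KOAc, PdCl2(dppf), dioxane, 80 °C) should give 2-(2,2-dimethyl-1,3-benzodioxol-5-yl)-4,4,5,5-tetramethyl-1,3,2-dioxaborolane F3. F3 (3.6 equiv) is then coupled with 10 using Pd(OAc)2, 2,9-dimethyl-1,10-phenanthroline and O2 (1 atm) in DMF at rt to 40 °C, coming back to the route at 14.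

Step 3. The O4 hydroxyl, wedged between two silyloxy groups, may be acylated so slowly that the O-acylisourea rearranges to the inert N-acylurea and the acid is used up. The fallback sets out from 5 and opens succinic anhydride, a small and strongly activated cyclic acyl donor (DMAP, Et3N, toluene, 80 °C). This should give 4-{[2,6-bis(tert-butyldimethylsilyloxy)-4-(tert-butoxycarbonyl)-4-hydroxycyclohexyl]oxy}-4-oxobutanoic acid, the 4-O-hemisuccinate of 5, F4. Its free carboxyl is then tert-butylated with isourea 2 (CH2Cl2, rt), coming back to the route at 7.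

**Further compounds**

F1 | step 5 | tert-butyl 1-O-acryloyl-4-O-(4-tert-butoxy-4-oxobutanoyl)-3,5-bis-O-(tert-butyldimethylsilyl)quinate | CC(C)(C)OC(=O)CCC(=O)O[C@H]1[C@H](O[Si](C)(C)C(C)(C)C)C[C@](OC(=O)C=C)(C(=O)OC(C)(C)C)C[C@H]1O[Si](C)(C)C(C)(C)C
F2 | step 5 | tert-butyl 1-O-acryloyl-4-O-(4-tert-butoxy-4-oxobutanoyl)quinate | CC(C)(C)OC(=O)CCC(=O)O[C@H]1[C@H](O)C[C@](OC(=O)C=C)(C(=O)OC(C)(C)C)C[C@H]1O
F3 | step 7 | 2-(2,2-dimethyl-1,3-benzodioxol-5-yl)-4,4,5,5-tetramethyl-1,3,2-dioxaborolane | CC1(C)Oc2ccc(cc2O1)B1OC(C)(C)C(C)(C)O1
F4 | step 3 | 4-O-hemisuccinate of tert-butyl 3,5-bis-O-(tert-butyldimethylsilyl)quinate | OC(=O)CCC(=O)O[C@H]1[C@H](O[Si](C)(C)C(C)(C)C)C[C@](O)(C(=O)OC(C)(C)C)C[C@H]1O[Si](C)(C)C(C)(C)C
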